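**Retrosynthetic overview**
1. Forward order in brief: actinol 1 + oleoyl chloride 2 → keto ester 3 → enol triflate 4 → C10 enal 5; then 5 + C30 aldehyde 6 → (titanium pinacolate 7) → target 8.
2. Key disconnection: the C7=C8 double bond of 8 is cut into the two formyl carbons of 5 and 6. Low-valent titanium joins them carbon to carbon, each normally electrophilic C=O carbon reacting as a ketyl-type, polarity-reversed carbon (mixed McMurry coupling), so the last step builds the whole C40 ester.
3. 5 ⇒ 4 (Pd formylation, C6–C7 bond) ⇒ 3 (enol triflation, sets the ring C5=C6 alkene) ⇒ 1 + 2 (acylation). The oleate doubles as the hydroxyl protecting group, and the (3R) carbinol centre is bought with 1.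
4. Rings: none is formed; both six-membered rings are bought intact (in 1 and in 6).

Assumption: 1 (bulk zeaxanthin intermediate), 2 and all-E 6 (food colourant E 160e) are taken as catalogue items; the target is (3R)-all-E-β-cryptoxanthin (9Z)-oleate as drawn.

**Step 1**
Reactants: 1 (4R,6R)-4-hydroxy-2,2,6-trimethylcyclohexan-1-one (actinol); 2 (9Z)-octadec-9-enoyl chloride (oleoyl chloride)
Product: 3 (1R,5R)-3,3,5-trimethyl-4-oxocyclohexyl (9Z)-octadec-9-enoate
Conditions: pyridine (1.5 equiv), DMAP (5 mol %), CH2Cl2, 0 °C → rt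
Reagents that add atoms: none
Why: DMAP-catalysed acylation (nucleophilic acyl substitution) of the unhindered secondary alcohol does not break the carbinol C–O bond, so the (R) centre of 1 is carried over unchanged and the ester then protects the oxygen for the rest of the route.

**Step 2**
Reactants: 3 (1R,5R)-3,3,5-trimethyl-4-oxocyclohexyl (9Z)-octadec-9-enoate
Product: 4 (1R)-3,5,5-trimethyl-4-[(trifluoromethanesulfonyl)oxy]cyclohex-3-en-1-yl (9Z)-octadec-9-enoate
Conditions: Tf2O (1.3 equiv), 2,6-di-tert-butyl-4-methylpyridine (1.5 equiv), CH2Cl2, 0 °C → rt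
Reagents that add atoms: trifluoromethanesulfonic anhydride (Tf2O), O=S(=O)(OS(=O)(=O)C(F)(F)F)C(F)(F)F
Why: Enol triflate formation by O-triflation of the ketone and loss of the only available α-hydrogen (the other α-carbon is quaternary) gives a single regioisomer with the tetrasubstituted C5=C6 alkene; the non-nucleophilic base leaves the ester alone, the methyl-bearing centre is erased on purpose, and the carbinol centre is untouched.

**Step 3**
Reactants: 4 (1R)-3,5,5-trimethyl-4-[(trifluoromethanesulfonyl)oxy]cyclohex-3-en-1-yl (9Z)-octadec-9-enoate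
Product: 5 (1R)-4-formyl-3,5,5-trimethylcyclohex-3-en-1-yl (9Z)-octadec-9-enoate [(3R)-3-oleoyloxy-β-cyclocitral]
Conditions: Pd(OAc)2 (5 mol %), 1,3-bis(diphenylphosphino)propane (7 mol %), CO/H2 (1:1, 5 bar), pyridine (2 equiv), DMF, 70 °C
Reagents that add atoms: carbon monoxide, [C-]#[O+]
Why: Palladium-catalysed reductive carbonylation (formylation) of a vinyl triflate proceeds by oxidative addition, CO insertion and hydrogenolysis of the acyl-palladium; the ester and the isolated Z alkene are inert to the CO-saturated phosphine catalyst, and no stereocentre is involved.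

**Step 4**
Reactants: 5 (1R)-4-formyl-3,5,5-trimethylcyclohex-3-en-1-yl (9Z)-octadec-9-enoate; 6 all-E-β-apo-8'-carotenal
Product: 8 (3R)-all-E-β-cryptoxanthin oleate (target CNP0152321.1), via titanium pinacolate 7 (not isolated)
Conditions: TiCl3(DME)1.5 (3 equiv per CHO), Zn(Cu) couple (3 equiv per Ti), DME, reflux, 2 h; then 5 (1 equiv) + 6 (3 equiv) in DME added over 6 h, 60 °C → reflux, Ar, dark; then n-heptane, 90 °C, 1 h; SiO2 (hexane → hexane/toluene)
Reagents that add atoms: none
Why: In this mixed McMurry reductive coupling, low-valent titanium gives one electron to each formyl group, so the two normally electrophilic carbonyl carbons react as ketyl-type, polarity-reversed carbons and join C7 to C8 as pinacolate 7, whose two allylic C–O bonds are then cleaved on titanium to the thermodynamically favoured 7E alkene (any 7Z residue equilibrates in hot heptane, which does not touch the isolated Z alkene of the oleate); the excess of purchased 6 steers 5 into the cross product (statistical ceiling 75 %), the two symmetric by-products carry zero and two ester groups and separate on silica, and the remote C3 centre is untouched.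

**Compound list**
1 | (4R,6R)-4-hydroxy-2,2,6-trimethylcyclohexan-1-one (actinol) | C[C@@H]1C[C@@H](O)CC(C)(C)C1=O | starting material
2 | (9Z)-octadec-9-enoyl chloride (oleoyl chloride) | CCCCCCCC/C=C\CCCCCCCC(=O)Cl | starting material
3 | (1R,5R)-3,3,5-trimethyl-4-oxocyclohexyl (9Z)-octadec-9-enoate | C[C@@H]1C[C@@H](OC(=O)CCCCCCC/C=C\CCCCCCCC)CC(C)(C)C1=O | intermediate
4 | (1R)-3,5,5-trimethyl-4-[(trifluoromethanesulfonyl)oxy]cyclohex-3-en-1-yl (9Z)-octadec-9-enoate | CCCCCCCC/C=C\CCCCCCCC(=O)O[C@@H]1CC(C)=C(OS(=O)(=O)C(F)(F)F)C(C)(C)C1 | intermediate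
5 | (1R)-4-formyl-3,5,5-trimethylcyclohex-3-en-1-yl (9Z)-octadec-9-enoate | CCCCCCCC/C=C\CCCCCCCC(=O)O[C@@H]1CC(C)=C(C=O)C(C)(C)C1 | intermediate
6 | (2E,4E,6E,8E,10E,12E,14E,16E)-2,6,11,15-tetramethyl-17-(2,6,6-trimethylcyclohex-1-en-1-yl)heptadeca-2,4,6,8,10,12,14,16-octaenal (all-E-β-apo-8'-carotenal) | O=C/C(C)=C/C=C/C(C)=C/C=C/C=C(C)/C=C/C=C(C)/C=C/C1=C(C)CCCC1(C)C | starting material
7 | 7,8-dihydro-7,8-dihydroxy derivative of 8, held as its titanium diolate (C7/C8 diastereomer mixture; SMILES shows the parent diol) | CCCCCCCC/C=C\CCCCCCCC(=O)O[C@@H]1CC(C)=C(C(O)C(O)/C(C)=C/C=C/C(C)=C/C=C/C=C(C)/C=C/C=C(C)/C=C/C2=C(C)CCCC2(C)C)C(C)(C)C1 | intermediate (not isolated)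
8 | (3R)-all-E-β,β-caroten-3-yl (9Z)-octadec-9-enoate [(3R)-β-cryptoxanthin oleate] | CCCCCCCC/C=C\CCCCCCCC(=O)O[C@@H]1CC(C)=C(/C=C/C(C)=C/C=C/C(C)=C/C=C/C=C(C)/C=C/C=C(C)/C=C/C2=C(C)CCCC2(C)C)C(C)(C)C1 | target

**Totals**
Total step count: 4. Longest linear sequence: 4 steps (1 → 3 → 4 → 5 → 8).

**Steps most likely to fail, with fallbacks**

Step 4 (mixed McMurry coupling). The risks are that homo-coupling of the easily reduced polyenal 6 outruns the cross-coupling, or that the oleate is attacked on long reflux. The fallback sets out from 5 and comes back to the route at 8. Aldehyde 5 is condensed with hydrazine hydrate (1.2 equiv, THF, rt; aldehyde condensation far outpaces ester hydrazinolysis) to the N-unsubstituted hydrazone (1R)-4-[(E)-hydrazinylidenemethyl]-3,5,5-trimethylcyclohex-3-en-1-yl (9Z)-octadec-9-enoate F1. The former formyl carbon of F1 now reacts as a carbanion equivalent: with [RuCl2(p-cymene)]2, Me2PCH2CH2PMe2 and K3PO4 in THF at 45 °C it adds to the formyl carbon of 6 (1 equiv), and the adduct loses N2 and water to give 8 directly. Only the hydrazone can be the nucleophile and only 6 the electrophile, so no symmetric dimers form. This ruthenium-catalysed hydrazone olefination is a known reaction type but is untested on polyenals, so it is itself a risky step.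

Step 3 (formylation of a tetrasubstituted, doubly flanked vinyl triflate). The risks are slow CO insertion and plain reduction of the triflate to the alkene. The fallback sets out from 4 and comes back at 5. Stille hydroxymethylation of 4 with Bu3SnCH2OH (Pd(PPh3)4, LiCl, 1,4-dioxane, 100 °C) gives the allylic alcohol (1R)-4-(hydroxymethyl)-3,5,5-trimethylcyclohex-3-en-1-yl (9Z)-octadec-9-enoate F2, which MnO2 (CH2Cl2, rt) oxidises chemoselectively to 5.

Step 2 (electrophilic triflation of a hindered ketone beside an ester). The risk is sluggish enolisation and low conversion. The fallback sets out from 1 and comes back at 4. Alcohol 1 is silylated (TBSCl, imidazole, DMF) to (4R,6R)-4-[(tert-butyldimethylsilyl)oxy]-2,2,6-trimethylcyclohexan-1-one F3. Its lithium enolate (lithium diisopropylamide, LiN(iPr)2, THF, −78 °C) is trapped with PhNTf2 to give (4R)-4-[(tert-butyldimethylsilyl)oxy]-2,6,6-trimethylcyclohex-1-en-1-yl trifluoromethanesulfonate F4. HF·pyridine (THF, 0 °C) frees (4R)-4-hydroxy-2,6,6-trimethylcyclohex-1-en-1-yl trifluoromethanesulfonate F5, and acylation with 2 (pyridine, DMAP, CH2Cl2) gives 4.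

**Further compounds**
F1 | step 4 | (1R)-4-[(E)-hydrazinylidenemethyl]-3,5,5-trimethylcyclohex-3-en-1-yl (9Z)-octadec-9-enoate | CCCCCCCC/C=C\CCCCCCCC(=O)O[C@@H]1CC(C)=C(/C=N/N)C(C)(C)C1
F2 | step 3 | (1R)-4-(hydroxymethyl)-3,5,5-trimethylcyclohex-3-en-1-yl (9Z)-octadec-9-enoate | CCCCCCCC/C=C\CCCCCCCC(=O)O[C@@H]1CC(C)=C(CO)C(C)(C)C1
F3 | step 2 | (4R,6R)-4-[(tert-butyldimethylsilyl)oxy]-2,2,6-trimethylcyclohexan-1-one | C[C@@H]1C[C@@H](O[Si](C)(C)C(C)(C)C)CC(C)(C)C1=O
F4 | step 2 | (4R)-4-[(tert-butyldimethylsilyl)oxy]-2,6,6-trimethylcyclohex-1-en-1-yl trifluoromethanesulfonate | CC(C)(C)[Si](C)(C)O[C@@H]1CC(C)=C(OS(=O)(=O)C(F)(F)F)C(C)(C)C1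
F5 | step 2 | (4R)-4-hydroxy-2,6,6-trimethylcyclohex-1-en-1-yl trifluoromethanesulfonate | O[C@@H]1CC(C)=C(OS(=O)(=O)C(F)(F)F)C(C)(C)C1
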